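## Analysis of the target

- The target (19) is a flavone: benzo ring A fused to pyranone ring C (a 4H-chromen-4-one), with aryl ring B on C2. It has no stereocentre, so the whole problem is the substitution pattern and telling eight oxygens apart.
- Ring A is fully substituted: OH at C5, OMe at C6, OH at C7 and OMe at C8, between the ring-fusion carbons C4a and C8a. C3 carries a methoxyl, and ring B carries OMe at C2' and C5' and OH at C4'.
- Three phenols (O5, O7, O4') must end free beside five methyl ethers. They therefore have to travel under groups that are not methyl and that come off without harming aryl methyl ethers.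
- The free polyphenol is electron-rich and oxidises easily in base and air. The pyranone opens at C2 under strong hydroxide or alkoxide, and methyl ethers near the carbonyl are at risk from strong Lewis acids.
- The difficulty lies in ring A. The classical flavone syntheses start from a 2-hydroxyaryl ketone, which here would be a hexasubstituted benzene with five oxygens in a fixed order and O1 distinguished from O5 and O7.
- The strategy rests on what remains when the O1–C8a bond is removed. C8a then bears hydrogen, the only hydrogen on ring A, and ring A becomes the pattern of syringaldehyde (1) with one more oxygen at C5. This C8a–H lies ortho to the C8 methoxyl and para to the C6 methoxyl, the position at which an oxidised alkoxyarene takes up an oxygen nucleophile.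

## Retrosynthetic reasoning

**Unmasking (19 from 18 from 17).** The last two steps only remove protecting groups. O5 and O7 are carried as benzyl ethers, which keep ring A electron-rich for the key step and leave by hydrogenolysis of 18. O4' is carried as a pivalate in 17. It makes ring B the electron-poorer arene during the oxidation, survives organomagnesium and enolate chemistry, and leaves by mild methanolysis. Two unmasking steps in place of one are the price of differentiating the two rings electronically.

**Key disconnection (17 from 16), bond O1–C8a.** This is the bond that classical routes buy in with the starting phenol, which forces a sixth substituent onto ring A before the skeleton exists. Cutting it leaves the open 2-methoxy-1,3-diketone 16, whose two aryl ketone halves are both simple. The forward reaction must remove two electrons and two protons and join the enol oxygen on the ring B side to C8a–H of ring A, and it must not close the other way onto C6' of ring B.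

**Diketone (16 from 15, 15 from 14 and 4), bond C3–C4 in flavone numbering.** Diketone 16 is the oxidation product of aldol 15, formed from enolate 14 of methoxymethyl ketone 13 and aldehyde 4. The opposite pairing (ring B aldehyde, ring A methoxymethyl ketone) is not used, because 4 comes directly from 1 whereas a ring A methoxymethyl ketone would cost further steps. The two stereocentres of 15 need no control because the oxidation removes one and makes the other enolisable. Direct C-acylation of 13 at the diketone oxidation level is held in reserve.

**Ring A aldehyde (4 from 3 from 2 from 1).** Aldehyde 1 already has the C6, C7 and C8 oxygens of the target. The missing oxygen (future O5) goes in at C2 through bromide 2 and a copper-mediated hydroxylation to 3. The free phenol is kept during this step because its phenoxide shields the aldehyde from base. Both phenols of 3 are then benzylated to give 4.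

**Ring B ketone (13 from 12 and 11).** The aryl–carbonyl bond C1'–C2 is cut to Grignard reagent 12 and Weinreb amide 11, which is made from acid chloride 10. A Lewis-acid acylation of the arene with 10 would be shorter, but alkoxyacetyl cations tend to decarbonylate and then alkoxymethylate the ring, so it is avoided. Reagent 12 comes from iodide 9, the pivalate of iodophenol 8. Phenol 8 arises by iodination of 7 para to the hydroxyl, and 7 from aldehyde 5 through formate 6.

## Alternatives that were turned down

**Alternative 1:** aryne insertion.
- Disconnection: O1–C8a, C4a–C4 and O1–C2. Ring A is supplied as the aryne A1 (3,5-bis(benzyloxy)-4-methoxybenzyne) and the rest as the α-methoxycinnamic acid A2.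
- Forward key step: a fluoride source releases A1 from a silyl triflate precursor. The carboxylate oxygen of A2 adds to the aryne carbon remote from the flanking benzyloxy group, the aryl anion next to that group takes the acyl group, and the phenoxide closes ring C by conjugate addition to give the trans flavanone A3.
- For it: three bonds form in one flask, the route is highly convergent, the reaction type has precedent, and all three phenols are benzyl ethers, so one hydrogenolysis would unmask them. On convergence and precedent it is stronger than the chosen route.
- Against it: A3 has hydrogen at C8 and is a flavanone. A tetra-oxygenated aryne would have alkoxy groups on both flanks of the triple bond and no bias for where oxygen and carbon add, so C8 must be left open. After the key step C8 still has to be oxygenated and methylated and C2–C3 dehydrogenated, on an electron-rich substrate. The precursor of A1 is itself a pentasubstituted arene needing several steps.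
- Comparison: the chosen route offers the C8 methoxyl from 1 at the outset, the flavone oxidation level directly from the key step, and a ring A building block (4) three steps from a commodity aldehyde.

**Alternative 2:** squarate ring expansion.
- Disconnection: C8–C8a and C4a–C5, so ring A is built last. A C5-metallated 4-pyranone that already carries ring B and the C3 methoxyl adds to the mixed squaric ester A4 to give the cyclobutenone A5.
- Forward key step: on heating, A5 opens to a dienylketene. The ketene carbon bonds to the pyranone C–H next to the ring oxygen, and tautomerisation gives the hydroquinone A6 (5,8-dihydroxy, 6-methoxy, 7-tert-butoxy).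
- For it: all four ring A oxygens come from the squarate in their final positions. O7 is already distinct as a tert-butyl ether, and O5–H is chelated to C4=O, so selective methylation of O8 is credible. The key step is thermal, needs no reagent and has wide precedent for aryl- and alkenylcyclobutenones. On these points it is stronger than the chosen route.
- Against it: the metallated pyranone needs its own multistep synthesis. The two carbonyls of A4 differ only in a remote methoxy versus tert-butoxy group, so the addition may not discriminate, and the wrong regiochemistry exchanges the C6 and C7 labels. A6 is an air-sensitive hydroquinone, and three operations (methylation, tert-butyl removal, debenzylation) follow the key step.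
- Comparison: the chosen route takes the ring A oxygens from 1, where their positions are unambiguous, and is clearly shorter.

**Alternative 3:** fluorine placeholders.
- Disconnection: the C5–O and C7–O bonds; no ring is cut. The two phenolic oxygens are replaced by fluorine in the difluoroflavone A7.
- Forward key step: a benzyl alkoxide displaces both fluorides of A7 by addition–elimination, C5 being ortho and C7 para to the C4 carbonyl, to give the tribenzyl ether A8.
- For it: nucleophilic aromatic substitution on fluorinated chromones is a known reaction type, no ring closure is at stake, and A8 needs a single hydrogenolysis, one step fewer after the key step than the chosen route. Its key step is the safer one.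
- Against it: each fluorine is flanked by electron-donating methoxyls (C7–F by two), which lower the activation and crowd the site, and the alkoxide can also add at C2 of the pyranone. Above all, A7 requires a 2-hydroxyaryl ketone with two fluorines and two methoxyls in fixed order, again a hexasubstituted ring A, to be built from fluoroarenes by several directed metalations.
- Comparison: the risk moves from the key step into a long precursor synthesis. The chosen route reaches its key-step precursor 16 by ten routine steps from commodity aldehydes and puts its risk into one step that has a known-chemistry fallback.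

Key step: step 11

Remark on the chemistry: the electrolysis in step 11 is written for an undivided cell, so protons are reduced at the cathode and dihydrogen is the only co-product.

## Route

Step 1
Reactants: 1 syringaldehyde (4-hydroxy-3,5-dimethoxybenzaldehyde)
Product: 2 2-bromo-4-hydroxy-3,5-dimethoxybenzaldehyde
Conditions: Br2 (1.05 equiv), AcOH, rt
Reagents that add atoms: bromine, BrBr
Why: Electrophilic aromatic bromination; the two open positions of 1 (C2 and C6) are equivalent, each ortho to one methoxyl and para to the other, so only one monobromide can form. The acidic, unbuffered medium keeps the phenol un-ionised, which disfavours ipso attack at the formyl-bearing carbon para to the hydroxyl.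

Step 2
Reactants: 2 2-bromo-4-hydroxy-3,5-dimethoxybenzaldehyde
Product: 3 2,4-dihydroxy-3,5-dimethoxybenzaldehyde
Conditions: NaOH, CuSO4 (cat.), H2O, reflux, N2; then HCl
Reagents that add atoms: sodium hydroxide, [Na+].[OH-]
Why: Copper-mediated (Ullmann-type) hydroxylation of an aryl bromide in hot aqueous alkali, the reaction type that turns bromovanillins into hydroxyvanillins. The 4-phenoxide makes the aldehyde a vinylogous carboxylate and keeps it out of the Cannizzaro reaction, and the meta relation of the two hydroxyls in 3 makes it less prone to air oxidation than a catechol.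

Step 3
Reactants: 3 2,4-dihydroxy-3,5-dimethoxybenzaldehyde
Product: 4 2,4-bis(benzyloxy)-3,5-dimethoxybenzaldehyde
Conditions: BnBr (2.5 equiv), K2CO3, DMF, 60 °C
Reagents that add atoms: benzyl bromide, BrCc1ccccc1
Why: Williamson ether synthesis on both phenols; excess halide in warm DMF also alkylates the 2-hydroxyl that is hydrogen-bonded to the aldehyde.

Step 4
Reactants: 5 2,5-dimethoxybenzaldehyde
Product: 7 2,5-dimethoxyphenol, via 2,5-dimethoxyphenyl formate 6 (not isolated)
Conditions: mCPBA, CH2Cl2, 0 °C to rt; aq. NaHCO3 wash; then K2CO3 (cat.), MeOH, rt
Reagents that add atoms: 3-chloroperoxybenzoic acid, OOC(=O)c1cccc(Cl)c1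
Why: Baeyer–Villiger oxidation of an electron-rich benzaldehyde (Dakin-type), in which the methoxy-substituted aryl group migrates in preference to hydrogen; the formate 6 is then cleaved by transesterification without purification.

Step 5
Reactants: 7 2,5-dimethoxyphenol
Product: 8 4-iodo-2,5-dimethoxyphenol
Conditions: N-iodosuccinimide, MeCN, 0 °C
Reagents that add atoms: N-iodosuccinimide, O=C1CCC(=O)N1I
Why: Electrophilic iodination of a phenol at the position para to the hydroxyl and ortho to a methoxyl; the other doubly activated position is flanked by two substituents. A mild iodine source at low temperature is chosen to avoid oxidation of the electron-rich phenol to a quinone.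

Step 6
Reactants: 8 4-iodo-2,5-dimethoxyphenol
Product: 9 4-iodo-2,5-dimethoxyphenyl pivalate
Conditions: PivCl, Et3N, DMAP (cat.), CH2Cl2, 0 °C to rt
Reagents that add atoms: pivaloyl chloride, CC(C)(C)C(Cl)=O
Why: Phenol acylation under nucleophilic catalysis. The hindered pivalate is chosen because it withstands the Grignard and enolate steps and later makes ring B the electron-poorer arene.

Step 7
Reactants: 10 methoxyacetyl chloride
Product: 11 N,2-dimethoxy-N-methylacetamide
Conditions: MeNHOMe·HCl, pyridine, CH2Cl2, 0 °C to rt
Reagents that add atoms: N,O-dimethylhydroxylamine hydrochloride, CNOC.Cl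
Why: Acylation of an amine by an acid chloride to give a Weinreb amide; pyridine rather than a trialkylamine limits ketene formation from 10.

Step 8
Reactants: 9 4-iodo-2,5-dimethoxyphenyl pivalate; 11 N,2-dimethoxy-N-methylacetamide
Product: 13 2,5-dimethoxy-4-(methoxyacetyl)phenyl pivalate, via arylmagnesium chloride 12 (not isolated)
Conditions: i-PrMgCl·LiCl, THF, −20 °C; then 11, −20 to 0 °C; aq. NH4Cl
Reagents that add atoms: none
Why: Iodine–magnesium exchange with the turbo-Grignard reagent is fast at low temperature for an aryl iodide with an ortho methoxyl and tolerates the hindered aryl ester. The Weinreb ketone synthesis then stops at the chelated tetrahedral adduct, so no tertiary alcohol forms.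

Step 9
Reactants: 13 2,5-dimethoxy-4-(methoxyacetyl)phenyl pivalate; 4 2,4-bis(benzyloxy)-3,5-dimethoxybenzaldehyde
Product: 15 3-[2,4-bis(benzyloxy)-3,5-dimethoxyphenyl]-1-[2,5-dimethoxy-4-(pivaloyloxy)phenyl]-3-hydroxy-2-methoxypropan-1-one (racemic mixture of syn/anti diastereomers), via lithium enolate 14 (not isolated)
Conditions: LiN(SiMe3)2, THF, −78 °C; then 4, −78 °C; aq. NH4Cl at −78 °C
Reagents that add atoms: none
Why: Aldol addition of a lithium enolate (chelated by the α-methoxyl) to a non-enolisable aldehyde, quenched cold to prevent retro-aldol cleavage. Two stereocentres form without control; this does not matter because step 10 turns the carbinol carbon into a carbonyl and makes the other centre enolisable.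

Step 10
Reactants: 15 3-[2,4-bis(benzyloxy)-3,5-dimethoxyphenyl]-1-[2,5-dimethoxy-4-(pivaloyloxy)phenyl]-3-hydroxy-2-methoxypropan-1-one
Product: 16 1-[2,4-bis(benzyloxy)-3,5-dimethoxyphenyl]-3-[2,5-dimethoxy-4-(pivaloyloxy)phenyl]-2-methoxypropane-1,3-dione (racemic)
Conditions: Dess–Martin periodinane, CH2Cl2, 0 °C to rt
Reagents that add atoms: none
Why: Dess–Martin oxidation of a β-hydroxy ketone to a 1,3-diketone under non-basic conditions that do not promote retro-aldol cleavage; benzyl ethers and the pivalate are inert. The carbinol stereocentre is removed, and the remaining one between the carbonyls is racemic and labile by enolisation.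

Step 11
Reactants: 16 1-[2,4-bis(benzyloxy)-3,5-dimethoxyphenyl]-3-[2,5-dimethoxy-4-(pivaloyloxy)phenyl]-2-methoxypropane-1,3-dione
Product: 17 5,7-bis(benzyloxy)-2-[2,5-dimethoxy-4-(pivaloyloxy)phenyl]-3,6,8-trimethoxy-4H-chromen-4-one
Conditions: graphite anode, Pt cathode, undivided cell, constant current (about 2.2 F/mol), n-Bu4NPF6, 2,4,6-collidine, (CF3)2CHOH–CH2Cl2, rt
Reagents that add atoms: none
Why: Proposed new method: in the fluorinated alcohol the diketone 16 equilibrates with its enol, and the anode removes one electron from ring A, the more electron-rich arene (four alkoxy groups, two of them para to each other), or from the enol itself; in either case the enol oxygen on the ring B side bonds to C8a, the only C–H of ring A, a second electron and the C8a proton are lost, and the aromatic chromone 17 results while protons are reduced to dihydrogen at the cathode. The closest known reaction types are the anodic dehydrogenative lactonisation of biaryl-2-carboxylic acids to benzocoumarins and anodic C–H/O–H cyclisations of anilides to benzoxazoles; closure of a pyranone by a diketone enol oxygen onto an arene C–H has not been shown. Ring C closes through a six-membered transition state at a trigonal ring carbon (6-endo-trig counted on the C4a–C8a bond), and attack through the central carbon is excluded because it would make a four-membered ring. No stereocentre is formed, and the labile one at the central carbon of 16 disappears as that carbon becomes sp2. The step needs site selectivity for ring A over C6' of ring B, which the ring A side oxygen could reach: ring B carries only two ether donors and an electron-withdrawing pivalate, and C6' has no oxygen para to it, whereas C8a is para to the C6 methoxyl and ortho to the C8 methoxyl. Attack at the benzyloxy-bearing carbon on the other side of the acyl group has no proton to lose and should revert. A hindered base is used because an unhindered pyridine would itself add to the arene radical cation. The flavone 17, whose carbonyl is held coplanar with ring A and whose new oxygen is part of a vinylogous ester, should be harder to oxidise than 16, which limits over-oxidation.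

Step 12
Reactants: 17 5,7-bis(benzyloxy)-2-[2,5-dimethoxy-4-(pivaloyloxy)phenyl]-3,6,8-trimethoxy-4H-chromen-4-one
Product: 18 5,7-bis(benzyloxy)-2-(4-hydroxy-2,5-dimethoxyphenyl)-3,6,8-trimethoxy-4H-chromen-4-one
Conditions: K2CO3 (0.5 equiv), MeOH–THF, rt to 40 °C; aq. NH4Cl
Reagents that add atoms: none
Why: Base-catalysed transesterification; the aryloxide is a good leaving group, so the aryl pivalate is cleaved under conditions that leave benzyl ethers, methyl ethers and the pyranone untouched.

Step 13
Reactants: 18 5,7-bis(benzyloxy)-2-(4-hydroxy-2,5-dimethoxyphenyl)-3,6,8-trimethoxy-4H-chromen-4-one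
Product: 19 5,7-dihydroxy-2-(4-hydroxy-2,5-dimethoxyphenyl)-3,6,8-trimethoxy-4H-chromen-4-one (5,7,4'-trihydroxy-3,6,8,2',5'-pentamethoxyflavone)
Conditions: H2 (1 atm), Pd/C, EtOAc–MeOH, rt
Reagents that add atoms: none
Why: Catalytic hydrogenolysis of aryl benzyl ethers; the tetrasubstituted C2=C3 bond of the flavone, part of a vinylogous ester, should not be reduced at one atmosphere and room temperature.

## Compound list

1 | syringaldehyde (4-hydroxy-3,5-dimethoxybenzaldehyde) | COc1cc(C=O)cc(OC)c1O | starting material
2 | 2-bromo-4-hydroxy-3,5-dimethoxybenzaldehyde | COc1cc(C=O)c(Br)c(OC)c1O | intermediate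
3 | 2,4-dihydroxy-3,5-dimethoxybenzaldehyde | COc1cc(C=O)c(O)c(OC)c1O | intermediate
4 | 2,4-bis(benzyloxy)-3,5-dimethoxybenzaldehyde | COc1cc(C=O)c(OCc2ccccc2)c(OC)c1OCc1ccccc1 | intermediate
5 | 2,5-dimethoxybenzaldehyde | COc1ccc(OC)c(C=O)c1 | starting material
6 | 2,5-dimethoxyphenyl formate | COc1ccc(OC)c(OC=O)c1 | intermediate (not isolated)
7 | 2,5-dimethoxyphenol | COc1ccc(OC)c(O)c1 | intermediate
8 | 4-iodo-2,5-dimethoxyphenol | COc1cc(I)c(OC)cc1O | intermediate
9 | 4-iodo-2,5-dimethoxyphenyl pivalate | COc1cc(I)c(OC)cc1OC(=O)C(C)(C)C | intermediate
10 | methoxyacetyl chloride | COCC(Cl)=O | starting material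
11 | N,2-dimethoxy-N-methylacetamide | COCC(=O)N(C)OC | intermediate
12 | [2,5-dimethoxy-4-(pivaloyloxy)phenyl]magnesium chloride (LiCl complex) | COc1cc([Mg]Cl)c(OC)cc1OC(=O)C(C)(C)C | intermediate (not isolated)
13 | 2,5-dimethoxy-4-(methoxyacetyl)phenyl pivalate (1-[2,5-dimethoxy-4-(pivaloyloxy)phenyl]-2-methoxyethan-1-one) | COCC(=O)c1cc(OC)c(OC(=O)C(C)(C)C)cc1OC | intermediate
14 | lithium (Z)-1-[2,5-dimethoxy-4-(pivaloyloxy)phenyl]-2-methoxyethen-1-olate (geometry presumed from chelation, of no consequence) | [Li]O/C(=C\OC)c1cc(OC)c(OC(=O)C(C)(C)C)cc1OC | intermediate (not isolated)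
15 | 3-[2,4-bis(benzyloxy)-3,5-dimethoxyphenyl]-1-[2,5-dimethoxy-4-(pivaloyloxy)phenyl]-3-hydroxy-2-methoxypropan-1-one (racemic, mixture of syn and anti diastereomers) | COc1cc(C(O)C(OC)C(=O)c2cc(OC)c(OC(=O)C(C)(C)C)cc2OC)c(OCc2ccccc2)c(OC)c1OCc1ccccc1 | intermediate
16 | 1-[2,4-bis(benzyloxy)-3,5-dimethoxyphenyl]-3-[2,5-dimethoxy-4-(pivaloyloxy)phenyl]-2-methoxypropane-1,3-dione (racemic, labile centre) | COc1cc(C(=O)C(OC)C(=O)c2cc(OC)c(OC(=O)C(C)(C)C)cc2OC)c(OCc2ccccc2)c(OC)c1OCc1ccccc1 | intermediate
17 | 5,7-bis(benzyloxy)-2-[2,5-dimethoxy-4-(pivaloyloxy)phenyl]-3,6,8-trimethoxy-4H-chromen-4-one | COc1cc(-c2oc3c(OC)c(OCc4ccccc4)c(OC)c(OCc4ccccc4)c3c(=O)c2OC)c(OC)cc1OC(=O)C(C)(C)C | intermediate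
18 | 5,7-bis(benzyloxy)-2-(4-hydroxy-2,5-dimethoxyphenyl)-3,6,8-trimethoxy-4H-chromen-4-one | COc1cc(-c2oc3c(OC)c(OCc4ccccc4)c(OC)c(OCc4ccccc4)c3c(=O)c2OC)c(OC)cc1O | intermediate
19 | 5,7,4'-trihydroxy-3,6,8,2',5'-pentamethoxyflavone | COc1cc(-c2oc3c(OC)c(O)c(OC)c(O)c3c(=O)c2OC)c(OC)cc1O | target

## Step count and least certain steps

Total step count: 13. Longest linear sequence: 9 steps, from 5 to 19 (steps 4, 5, 6, 8, 9, 10, 11, 12, 13). The ring A branch from 1 is 8 steps (1, 2, 3, 9 to 13), and step 7 is a one-step side branch.

**Step 11 (key step, the proposed new method).**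
- What may go wrong: oxidation of ring B in place of ring A, with closure in the wrong direction; oxidation at the central methoxy-bearing carbon of the enolised diketone, followed by capture of solvent or C–C cleavage; loss of a benzyl group from the ring A radical cation; further oxidation of the product. The relative oxidation potentials of the two rings are argued from substituent effects only.
- Fallback, by known chemistry, from 4 back to 17:
  - Aldehyde 4 is brominated at its only free ring position (NBS, MeCN) to 2,4-bis(benzyloxy)-6-bromo-3,5-dimethoxybenzaldehyde F1.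
  - Aldol addition of enolate 14 to F1 gives 3-[2,4-bis(benzyloxy)-6-bromo-3,5-dimethoxyphenyl]-1-[2,5-dimethoxy-4-(pivaloyloxy)phenyl]-3-hydroxy-2-methoxypropan-1-one F2.
  - Dess–Martin oxidation gives 1-[2,4-bis(benzyloxy)-6-bromo-3,5-dimethoxyphenyl]-3-[2,5-dimethoxy-4-(pivaloyloxy)phenyl]-2-methoxypropane-1,3-dione F3.
  - Copper-catalysed intramolecular O-arylation of the diketone enolate (CuI, 1,10-phenanthroline, K2CO3, DMF, 90 °C), the established cyclisation of 1-(2-haloaryl)-1,3-diketones to chromones, returns to 17. The bromide fixes the direction of closure. If the pivalate is lost under these conditions, the product is 18, the next compound of the route.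

**Step 2.**
- What may go wrong: sluggish substitution at a bromide flanked by formyl and methoxyl groups, with hydrodebromination or demethylation in hot alkali taking over.
- Fallback, from 2 back to 4:
  - The phenol of 2 is benzylated (BnBr, K2CO3, DMF) to 4-(benzyloxy)-2-bromo-3,5-dimethoxybenzaldehyde F4.
  - Miyaura borylation (B2pin2, PdCl2(dppf), KOAc, dioxane, 90 °C) gives 4-(benzyloxy)-3,5-dimethoxy-2-(4,4,5,5-tetramethyl-1,3,2-dioxaborolan-2-yl)benzaldehyde F5.
  - Oxidation with trimethylamine N-oxide, chosen over peroxide to avoid Dakin cleavage of the aldehyde, gives 4-(benzyloxy)-2-hydroxy-3,5-dimethoxybenzaldehyde F6.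
  - A second benzylation gives 4.

**Step 8.**
- What may go wrong: intermolecular transfer of the pivaloyl group to the aryl Grignard reagent, or incomplete iodine–magnesium exchange on the electron-rich ring.
- Fallback, from 9 back to 13: zinc insertion (Zn dust, LiCl, THF, 40 °C) gives [2,5-dimethoxy-4-(pivaloyloxy)phenyl]zinc iodide F7, which does not attack esters. A Negishi-type acylation with acid chloride 10 under Pd(PPh3)4 catalysis gives 13 directly.

**Step 9.**
- What may go wrong: reversal of the aldol addition on warming or work-up, favoured by the hindered, electron-rich aldehyde; attack of the amide base on the pivalate.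
- Fallback, from 4 back to 16:
  - Pinnick oxidation of 4 (NaClO2, NaH2PO4, 2-methyl-2-butene, t-BuOH–H2O) gives 2,4-bis(benzyloxy)-3,5-dimethoxybenzoic acid F8.
  - Oxalyl chloride with catalytic DMF gives 2,4-bis(benzyloxy)-3,5-dimethoxybenzoyl chloride F9.
  - Soft enolisation of 13 (MgBr2·OEt2, i-Pr2NEt, CH2Cl2) and C-acylation with F9 gives 16 directly, bypassing 15 and step 10.

## Further compounds

F1 | step 11 | 2,4-bis(benzyloxy)-6-bromo-3,5-dimethoxybenzaldehyde | COc1c(Br)c(C=O)c(OCc2ccccc2)c(OC)c1OCc1ccccc1
F2 | step 11 | 3-[2,4-bis(benzyloxy)-6-bromo-3,5-dimethoxyphenyl]-1-[2,5-dimethoxy-4-(pivaloyloxy)phenyl]-3-hydroxy-2-methoxypropan-1-one (racemic, mixture of diastereomers) | COc1c(Br)c(C(O)C(OC)C(=O)c2cc(OC)c(OC(=O)C(C)(C)C)cc2OC)c(OCc2ccccc2)c(OC)c1OCc1ccccc1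
F3 | step 11 | 1-[2,4-bis(benzyloxy)-6-bromo-3,5-dimethoxyphenyl]-3-[2,5-dimethoxy-4-(pivaloyloxy)phenyl]-2-methoxypropane-1,3-dione (racemic) | COc1c(Br)c(C(=O)C(OC)C(=O)c2cc(OC)c(OC(=O)C(C)(C)C)cc2OC)c(OCc2ccccc2)c(OC)c1OCc1ccccc1
F4 | step 2 | 4-(benzyloxy)-2-bromo-3,5-dimethoxybenzaldehyde | COc1cc(C=O)c(Br)c(OC)c1OCc1ccccc1
F5 | step 2 | 4-(benzyloxy)-3,5-dimethoxy-2-(4,4,5,5-tetramethyl-1,3,2-dioxaborolan-2-yl)benzaldehyde | COc1cc(C=O)c(B2OC(C)(C)C(C)(C)O2)c(OC)c1OCc1ccccc1
F6 | step 2 | 4-(benzyloxy)-2-hydroxy-3,5-dimethoxybenzaldehyde | COc1cc(C=O)c(O)c(OC)c1OCc1ccccc1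
F7 | step 8 | [2,5-dimethoxy-4-(pivaloyloxy)phenyl]zinc iodide | COc1cc([Zn]I)c(OC)cc1OC(=O)C(C)(C)C
F8 | step 9 | 2,4-bis(benzyloxy)-3,5-dimethoxybenzoic acid | COc1cc(C(=O)O)c(OCc2ccccc2)c(OC)c1OCc1ccccc1
F9 | step 9 | 2,4-bis(benzyloxy)-3,5-dimethoxybenzoyl chloride | COc1cc(C(=O)Cl)c(OCc2ccccc2)c(OC)c1OCc1ccccc1
A1 | alternative 1 | 3,5-bis(benzyloxy)-4-methoxybenzyne | C1#CC(OCc2ccccc2)=C(OC)C(OCc2ccccc2)=C1
A2 | alternative 1 | (Z)-3-[4-(benzyloxy)-2,5-dimethoxyphenyl]-2-methoxyprop-2-enoic acid | CO/C(C(=O)O)=C\c1cc(OC)c(OCc2ccccc2)cc1OC
A3 | alternative 1 | trans-5,7-bis(benzyloxy)-2-[4-(benzyloxy)-2,5-dimethoxyphenyl]-3,6-dimethoxychroman-4-one (racemic, one enantiomer drawn) | CO[C@@H]1C(=O)c2c(OCc3ccccc3)c(OC)c(OCc3ccccc3)cc2O[C@H]1c1cc(OC)c(OCc2ccccc2)cc1OC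
A4 | alternative 2 | 3-tert-butoxy-4-methoxycyclobut-3-ene-1,2-dione | COC1=C(OC(C)(C)C)C(=O)C1=O
A5 | alternative 2 | 4-{6-[4-(benzyloxy)-2,5-dimethoxyphenyl]-5-methoxy-4-oxo-4H-pyran-3-yl}-2-tert-butoxy-4-hydroxy-3-methoxycyclobut-2-en-1-one (racemic) | O=C1C(OC(C)(C)C)=C(OC)C1(O)c1coc(-c2cc(OC)c(OCc3ccccc3)cc2OC)c(OC)c1=O
A6 | alternative 2 | 2-[4-(benzyloxy)-2,5-dimethoxyphenyl]-7-tert-butoxy-5,8-dihydroxy-3,6-dimethoxy-4H-chromen-4-one | COc1cc(-c2oc3c(O)c(OC(C)(C)C)c(OC)c(O)c3c(=O)c2OC)c(OC)cc1OCc1ccccc1
A7 | alternative 3 | 2-[4-(benzyloxy)-2,5-dimethoxyphenyl]-5,7-difluoro-3,6,8-trimethoxy-4H-chromen-4-one | COc1cc(-c2oc3c(OC)c(F)c(OC)c(F)c3c(=O)c2OC)c(OC)cc1OCc1ccccc1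
A8 | alternative 3 | 5,7-bis(benzyloxy)-2-[4-(benzyloxy)-2,5-dimethoxyphenyl]-3,6,8-trimethoxy-4H-chromen-4-one | COc1cc(-c2oc3c(OC)c(OCc4ccccc4)c(OC)c(OCc4ccccc4)c3c(=O)c2OC)c(OC)cc1OCc1ccccc1
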